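A direct plan would set C3 on an acyclic malonate and build ring A around it afterwards: pig liver esterase half-hydrolysis of the prochiral aryl(methoxymethoxy)malonate A1 to half-ester A2, reduction to β-hydroxy ester A3, fluoride-triggered annulation with the aryne from silylaryl triflate A4 to the tris-MOM chromanone A5, then acid cleavage of three MOM groups.
Its weakest steps would be:
- The enzymatic desymmetrisation A1 → A2: the only stereocentre would rest on an esterase acting on a crowded α-aryl-α-alkoxy malonate, where neither sense nor level of selectivity can be predicted, and a quaternary centre cannot be corrected later.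
- The aryne annulation A3 + A4 → A5: it has no precedent for an aliphatic β-hydroxy ester, costs four steps for the silyl triflate of a simple ring, and needs both regiocontrol on the aryne and acylation faster than protonation of the aryl anion.
- The final acid treatment of A5: acid strong enough for a tertiary alkyl MOM ether would meet an ortho-prenylphenol (chroman formation) and an electron-rich tertiary benzylic ketol (ionisation and loss of water to the isoflavone).

**Retrosynthetic overview**
The C4(=O)–C3(OH)(aryl) unit of ring C is a benzoin retron, so the C3–C4 bond is cut, leaving an aldehyde carbon (C4, on ring A) and an aryl ketone carbon (C3, on ring B) held together only by the O1–C2 ether.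
Ring C is closed last, by an enantioselective carbene-catalysed crossed benzoin cyclisation of an acyclic keto aldehyde that forms C3–C4 and the quaternary carbinol C3 in one operation, with the tertiary OH formed free.
The keto aldehyde comes from a two-step salicylaldehyde fragment (ring A) and a three-step chloromethyl ketone fragment (ring B), joined by one O-alkylation.
The design needs no enzyme and no aryne, and no acid is used once the prenyl group is in place; the only protecting groups are two aryl SEM ethers, removed by fluoride.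

Key step: step 7

Assumption: the (5aS,10bR) antipode of the aminoindanol-derived triazolium salt is taken as the one that directs attack to the Re face of the ketone; both antipodes are commercial, and the other would be used, with nothing else changed, if the sense proves opposite.

**Route**

Step 1
Reactants: 1 2,4,6-trimethoxybenzaldehyde
Product: 2 2,6-dihydroxy-4-methoxybenzaldehyde
Conditions: AlCl3 (5 equiv), CH2Cl2, 0 °C → reflux; cold 1 M aq. HCl
Reagents that add atoms: none
Why: Chelation-directed ether cleavage (Lewis acid demethylation ortho to a carbonyl group): AlCl3 bound to the aldehyde oxygen is delivered through a six-membered chelate to the two flanking methoxy groups, which lose chloromethane, while the para methoxy group has no such assistance and should stay.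

Step 2
Reactants: 2 2,6-dihydroxy-4-methoxybenzaldehyde
Product: 3 2-hydroxy-4-methoxy-6-{[2-(trimethylsilyl)ethoxy]methoxy}benzaldehyde
Conditions: SEMCl (1.0 equiv), i-Pr2NEt, CH2Cl2, −10 °C → rt
Reagents that add atoms: 2-(trimethylsilyl)ethoxymethyl chloride (SEMCl), C[Si](C)(C)CCOCCl
Why: Williamson-type O-alkylation with an alkoxymethyl chloride: the two hydroxyl groups of 2 are equivalent, and once one has reacted the other is held in the hydrogen bond to the aldehyde and is far less nucleophilic, so the reaction should stop at the mono-ether, whose SEM group later keeps this phenol from quenching the carbene catalyst.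

Step 3
Reactants: 4 4-bromo-3-methoxyphenol
Product: 5 1-bromo-2-methoxy-4-{[2-(trimethylsilyl)ethoxy]methoxy}benzene
Conditions: SEMCl (1.1 equiv), i-Pr2NEt, CH2Cl2, 0 °C → rt
Reagents that add atoms: 2-(trimethylsilyl)ethoxymethyl chloride (SEMCl), C[Si](C)(C)CCOCCl
Why: Williamson-type O-alkylation of the phenol, which leaves the aryl bromide untouched and installs an acetal oxygen that directs the metalation of step 4 and is later removable by fluoride.

Step 4
Reactants: 5 1-bromo-2-methoxy-4-{[2-(trimethylsilyl)ethoxy]methoxy}benzene; 6 prenyl bromide (1-bromo-3-methylbut-2-ene)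
Product: 8 1-bromo-2-methoxy-3-(3-methylbut-2-en-1-yl)-4-{[2-(trimethylsilyl)ethoxy]methoxy}benzene, via aryllithium 7 (not isolated)
Conditions: LiTMP (lithium 2,2,6,6-tetramethylpiperidide, from TMPH and n-BuLi, 1.3 equiv), THF, −78 °C; then CuBr·SMe2 (10 mol %), 6, −78 → 0 °C
Reagents that add atoms: none
Why: Directed ortho-metalation: the hydrogen between the OMe and OSEM groups is the most acidic on the ring, the amide base cannot undergo bromine–lithium exchange, and the doubly oxygen-flanked aryllithium is already the most stable isomer so that a halogen dance has no driving force; copper-catalysed allylic substitution should then give the linear prenyl arene.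

Step 5
Reactants: 8 1-bromo-2-methoxy-3-(3-methylbut-2-en-1-yl)-4-{[2-(trimethylsilyl)ethoxy]methoxy}benzene; 9 2-chloro-N-methoxy-N-methylacetamide
Product: 12 2-chloro-1-[2-methoxy-3-(3-methylbut-2-en-1-yl)-4-{[2-(trimethylsilyl)ethoxy]methoxy}phenyl]ethan-1-one, via aryllithium 10 (not isolated), via lithium aminoalkoxide 11 (not isolated)
Conditions: n-BuLi (1.05 equiv), THF, −78 °C; then 9, −78 → −30 °C; sat. aq. NH4Cl
Reagents that add atoms: none
Why: Weinreb ketone synthesis: bromine–lithium exchange at −78 °C is faster than deprotonation of the benzylic-allylic CH2, the aryllithium adds to the amide carbonyl to give the chelated tetrahedral adduct 11 that cannot collapse before the quench, so no second addition occurs, and the C–Cl bond is not attacked at this temperature.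

Step 6
Reactants: 3 2-hydroxy-4-methoxy-6-{[2-(trimethylsilyl)ethoxy]methoxy}benzaldehyde; 12 2-chloro-1-[2-methoxy-3-(3-methylbut-2-en-1-yl)-4-{[2-(trimethylsilyl)ethoxy]methoxy}phenyl]ethan-1-one
Product: 13 4-methoxy-2-{2-[2-methoxy-3-(3-methylbut-2-en-1-yl)-4-{[2-(trimethylsilyl)ethoxy]methoxy}phenyl]-2-oxoethoxy}-6-{[2-(trimethylsilyl)ethoxy]methoxy}benzaldehyde
Conditions: K2CO3 (1.5 equiv), NaI (10 mol %), acetone, rt
Reagents that add atoms: none
Why: Williamson ether synthesis on an α-halo ketone, accelerated by in situ Finkelstein exchange to the iodo ketone, with a mild carbonate base at room temperature so that the intramolecular aldol condensation of the product to a benzofuran (Rap–Stoermer reaction) is held back.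

Step 7
Reactants: 13 4-methoxy-2-{2-[2-methoxy-3-(3-methylbut-2-en-1-yl)-4-{[2-(trimethylsilyl)ethoxy]methoxy}phenyl]-2-oxoethoxy}-6-{[2-(trimethylsilyl)ethoxy]methoxy}benzaldehyde
Product: 15 (3S)-3-hydroxy-7-methoxy-3-[2-methoxy-3-(3-methylbut-2-en-1-yl)-4-{[2-(trimethylsilyl)ethoxy]methoxy}phenyl]-5-{[2-(trimethylsilyl)ethoxy]methoxy}-2,3-dihydro-4H-chromen-4-one, via Breslow enaminol 14 (not isolated)
Conditions: (5aS,10bR)-2-(pentafluorophenyl)-5a,10b-dihydro-4H,6H-indeno[2,1-b][1,2,4]triazolo[4,3-d][1,4]oxazin-2-ium tetrafluoroborate (15 mol %), Et3N (15 mol %), degassed toluene, rt, Ar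
Reagents that add atoms: none
Why: The triazolylidene set free by Et3N adds to the aldehyde, proton transfer gives the Breslow enaminol 14, whose nucleophilic carbon (the later C4) adds to the tethered aryl ketone, and proton transfer with loss of the carbene leaves the tertiary α-ketol. The closest known reaction type is the enantioselective carbene-catalysed crossed aldehyde–ketone benzoin cyclisation of 2-(2-oxoalkoxy)benzaldehydes to 3-hydroxychroman-4-ones, aryl ketone acceptors included. Ring C is closed by a 6-exo-trig addition that forms C3–C4, after the O1–C2 ether has tied the two arenes together. The only stereocentre, C3, is set under catalyst control: the fused indane shields one face of the enaminol and a hydrogen bond from its OH to the ketone oxygen fixes the acceptor, so that C4 should add to the Re face of the ketone, which gives (3S). The step needs benzoin closure to outrun base-induced aldol closure of the OCH2 group onto the aldehyde, secured by a weak amine base in catalytic amount with an acidic N-pentafluorophenyl triazolium salt, and it needs the aldehyde alone to act as donor, secured because only an aldehyde can form the Breslow intermediate while the tethered ketone is the nearest acceptor. C3 then carries no hydrogen and cannot epimerise.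

Step 8
Reactants: 15 (3S)-3-hydroxy-7-methoxy-3-[2-methoxy-3-(3-methylbut-2-en-1-yl)-4-{[2-(trimethylsilyl)ethoxy]methoxy}phenyl]-5-{[2-(trimethylsilyl)ethoxy]methoxy}-2,3-dihydro-4H-chromen-4-one
Product: 16 (3S)-3,5-dihydroxy-3-[4-hydroxy-2-methoxy-3-(3-methylbut-2-en-1-yl)phenyl]-7-methoxy-2,3-dihydro-4H-chromen-4-one (EANPDB:LEGU_00502)
Conditions: Bu4NF (6 equiv), THF/DMPU, 45 °C; sat. aq. NH4Cl
Reagents that add atoms: none
Why: Fluoride-induced fragmentation of the two SEM ethers (attack at silicon, loss of ethene and of formaldehyde from the hemiformal) frees both phenols under non-acidic conditions, so that the ortho-prenylphenol cannot cyclise to a chroman and the C3 carbinol cannot ionise and dehydrate to the isoflavone, while C3, having no hydrogen, keeps its configuration.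

**Compound list**
1 | 2,4,6-trimethoxybenzaldehyde | COc1cc(OC)c(C=O)c(OC)c1 | starting material
2 | 2,6-dihydroxy-4-methoxybenzaldehyde | COc1cc(O)c(C=O)c(O)c1 | intermediate
3 | 2-hydroxy-4-methoxy-6-{[2-(trimethylsilyl)ethoxy]methoxy}benzaldehyde | COc1cc(O)c(C=O)c(OCOCC[Si](C)(C)C)c1 | intermediate
4 | 4-bromo-3-methoxyphenol | COc1cc(O)ccc1Br | starting material
5 | 1-bromo-2-methoxy-4-{[2-(trimethylsilyl)ethoxy]methoxy}benzene | COc1cc(OCOCC[Si](C)(C)C)ccc1Br | intermediate
6 | prenyl bromide (1-bromo-3-methylbut-2-ene) | CC(C)=CCBr | starting material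
7 | [3-bromo-2-methoxy-6-{[2-(trimethylsilyl)ethoxy]methoxy}phenyl]lithium (not isolated) | [Li]c1c(OC)c(Br)ccc1OCOCC[Si](C)(C)C | intermediate
8 | 1-bromo-2-methoxy-3-(3-methylbut-2-en-1-yl)-4-{[2-(trimethylsilyl)ethoxy]methoxy}benzene | COc1c(Br)ccc(OCOCC[Si](C)(C)C)c1CC=C(C)C | intermediate
9 | 2-chloro-N-methoxy-N-methylacetamide | CON(C)C(=O)CCl | starting material
10 | [2-methoxy-3-(3-methylbut-2-en-1-yl)-4-{[2-(trimethylsilyl)ethoxy]methoxy}phenyl]lithium (not isolated) | [Li]c1ccc(OCOCC[Si](C)(C)C)c(CC=C(C)C)c1OC | intermediate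
11 | lithium 2-chloro-1-[methoxy(methyl)amino]-1-[2-methoxy-3-(3-methylbut-2-en-1-yl)-4-{[2-(trimethylsilyl)ethoxy]methoxy}phenyl]ethan-1-olate (racemic; not isolated) | [Li]OC(CCl)(N(C)OC)c1ccc(OCOCC[Si](C)(C)C)c(CC=C(C)C)c1OC | intermediate
12 | 2-chloro-1-[2-methoxy-3-(3-methylbut-2-en-1-yl)-4-{[2-(trimethylsilyl)ethoxy]methoxy}phenyl]ethan-1-one | COc1c(C(=O)CCl)ccc(OCOCC[Si](C)(C)C)c1CC=C(C)C | intermediate
13 | 4-methoxy-2-{2-[2-methoxy-3-(3-methylbut-2-en-1-yl)-4-{[2-(trimethylsilyl)ethoxy]methoxy}phenyl]-2-oxoethoxy}-6-{[2-(trimethylsilyl)ethoxy]methoxy}benzaldehyde | COc1cc(OCC(=O)c2ccc(OCOCC[Si](C)(C)C)c(CC=C(C)C)c2OC)c(C=O)c(OCOCC[Si](C)(C)C)c1 | intermediate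
14 | Breslow enaminol: the aldehyde carbon of 13 as a C(OH)= unit doubly bonded to C3 of the (5aS,10bR)-2-(pentafluorophenyl)indeno-triazolo-oxazine (alkene geometry not defined; not isolated) | OC(c1c(OCC(=O)c2ccc(OCOCC[Si](C)(C)C)c(CC=C(C)C)c2OC)cc(OC)cc1OCOCC[Si](C)(C)C)=C1N(c2c(F)c(F)c(F)c(F)c2F)N=C2CO[C@H]3Cc4ccccc4[C@H]3N12 | intermediate
15 | (3S)-3-hydroxy-7-methoxy-3-[2-methoxy-3-(3-methylbut-2-en-1-yl)-4-{[2-(trimethylsilyl)ethoxy]methoxy}phenyl]-5-{[2-(trimethylsilyl)ethoxy]methoxy}-2,3-dihydro-4H-chromen-4-one | COc1cc(OCOCC[Si](C)(C)C)c2c(c1)OC[C@@](O)(c1ccc(OCOCC[Si](C)(C)C)c(CC=C(C)C)c1OC)C2=O | intermediate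
16 | (3S)-3,5-dihydroxy-3-[4-hydroxy-2-methoxy-3-(3-methylbut-2-en-1-yl)phenyl]-7-methoxy-2,3-dihydro-4H-chromen-4-one | COc1cc(O)c2c(c1)OC[C@@](O)(c1ccc(O)c(CC=C(C)C)c1OC)C2=O | target

**Step count**
Total steps: 8. Longest linear sequence: 6 steps (steps 3 to 8, from 4-bromo-3-methoxyphenol).

**Steps most likely to fail**

Step 7. The bulky chiral carbene may add too slowly to an aldehyde flanked by two ortho oxygen substituents, so that base-induced aldol closure to a 2-aroylbenzofuran takes over, or the facial selectivity at the ortho-substituted aryl ketone may be poor. The fallback sets C3 by enolate oxidation instead of C–C bond formation; it sets out from 3 and 8 and returns at 15. Vinylmagnesium bromide (2.2 equiv, THF, −78 → 0 °C) would add to 3 to give the allylic alcohol F1. MnO2 in CH2Cl2 would oxidise it to the aryl vinyl ketone F2, which should close by oxa-Michael addition in the same flask to the chromanone F3. α-Arylation of F3 with bromide 8 (Pd(OAc)2, 2-dicyclohexylphosphino-2′,4′,6′-triisopropylbiphenyl, NaOt-Bu, toluene, 80 °C) would give the racemic isoflavanone F4. Its sodium enolate (NaN(SiMe3)2, THF, −78 °C) is achiral, so both enantiomers converge, and hydroxylation with an enantiopure (camphorsulfonyl)oxaziridine (Davis reagent, antipode chosen for 3S) would give 15.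

Step 8. The non-chelated 4′-O-SEM ether needs warm fluoride, under which the cleavage may stall at a mono-ether or the phenoxide- and alkoxide-bearing ketol may undergo α-ketol rearrangement. The fallback replaces both acetals by allyl ethers that are removed by allyl transfer under neutral conditions; it sets out from 8 and 2 and returns at 16.
- Ring B: Bu4NF/DMPU at 60 °C on the robust bromide 8 would give the phenol F5, and allyl bromide/K2CO3 the allyl ether F6. Bromine–lithium exchange to the aryllithium F7 and addition to 9 through the lithium aminoalkoxide F8 would give the chloromethyl ketone F9, as in step 5.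
- Ring A: mono-allylation of 2 (allyl bromide, K2CO3, DMF) would give the salicylaldehyde F10.
- Assembly: alkylation of F10 with F9 as in step 6 would give the keto aldehyde F11. The benzoin cyclisation of step 7 would lead through the Breslow enaminol F12 to the bis-allyl ketol F13. Pd(PPh3)4 (5 mol %) with morpholine in THF at rt would transfer both allyl groups to the amine and give 16.

Step 6. Under carbonate the keto aldehyde may enolise at its OCH2 group and close onto the aldehyde (aldol condensation to the 2-aroylbenzofuran) as fast as the ether forms. The fallback makes the same C–O bond without base by a Mitsunobu reaction; it sets out from 12 and returns at 13. Sodium formate in DMF would displace chloride to give the formate ester F14, and methanolysis (MeOH, cat. NaHCO3) the α-hydroxy ketone F15. PPh3 and diisopropyl azodicarboxylate in toluene (0 °C → rt) would couple F15 with phenol 3 to give 13.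

**Further compounds**
F1 | step 7 | 1-[2-hydroxy-4-methoxy-6-{[2-(trimethylsilyl)ethoxy]methoxy}phenyl]prop-2-en-1-ol (racemic) | C=CC(O)c1c(O)cc(OC)cc1OCOCC[Si](C)(C)C
F2 | step 7 | 1-[2-hydroxy-4-methoxy-6-{[2-(trimethylsilyl)ethoxy]methoxy}phenyl]prop-2-en-1-one (not isolated) | C=CC(=O)c1c(O)cc(OC)cc1OCOCC[Si](C)(C)C
F3 | step 7 | 7-methoxy-5-{[2-(trimethylsilyl)ethoxy]methoxy}-2,3-dihydro-4H-chromen-4-one | COc1cc(OCOCC[Si](C)(C)C)c2c(c1)OCCC2=O
F4 | step 7 | 7-methoxy-3-[2-methoxy-3-(3-methylbut-2-en-1-yl)-4-{[2-(trimethylsilyl)ethoxy]methoxy}phenyl]-5-{[2-(trimethylsilyl)ethoxy]methoxy}-2,3-dihydro-4H-chromen-4-one (racemic) | COc1cc(OCOCC[Si](C)(C)C)c2c(c1)OCC(c1ccc(OCOCC[Si](C)(C)C)c(CC=C(C)C)c1OC)C2=O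
F5 | step 8 | 4-bromo-3-methoxy-2-(3-methylbut-2-en-1-yl)phenol | COc1c(Br)ccc(O)c1CC=C(C)C
F6 | step 8 | 1-bromo-2-methoxy-3-(3-methylbut-2-en-1-yl)-4-(prop-2-en-1-yloxy)benzene | COc1c(Br)ccc(OCC=C)c1CC=C(C)C
F7 | step 8 | [2-methoxy-3-(3-methylbut-2-en-1-yl)-4-(prop-2-en-1-yloxy)phenyl]lithium (not isolated) | [Li]c1ccc(OCC=C)c(CC=C(C)C)c1OC
F8 | step 8 | lithium 2-chloro-1-[methoxy(methyl)amino]-1-[2-methoxy-3-(3-methylbut-2-en-1-yl)-4-(prop-2-en-1-yloxy)phenyl]ethan-1-olate (racemic; not isolated) | [Li]OC(CCl)(N(C)OC)c1ccc(OCC=C)c(CC=C(C)C)c1OC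
F9 | step 8 | 2-chloro-1-[2-methoxy-3-(3-methylbut-2-en-1-yl)-4-(prop-2-en-1-yloxy)phenyl]ethan-1-one | COc1c(C(=O)CCl)ccc(OCC=C)c1CC=C(C)C
F10 | step 8 | 2-hydroxy-4-methoxy-6-(prop-2-en-1-yloxy)benzaldehyde | COc1cc(O)c(C=O)c(OCC=C)c1
F11 | step 8 | 4-methoxy-2-{2-[2-methoxy-3-(3-methylbut-2-en-1-yl)-4-(prop-2-en-1-yloxy)phenyl]-2-oxoethoxy}-6-(prop-2-en-1-yloxy)benzaldehyde | COc1cc(OCC(=O)c2ccc(OCC=C)c(CC=C(C)C)c2OC)c(C=O)c(OCC=C)c1
F12 | step 8 | Breslow enaminol of F11 with the (5aS,10bR) carbene (alkene geometry not defined; not isolated) | OC(c1c(OCC(=O)c2ccc(OCC=C)c(CC=C(C)C)c2OC)cc(OC)cc1OCC=C)=C1N(c2c(F)c(F)c(F)c(F)c2F)N=C2CO[C@H]3Cc4ccccc4[C@H]3N12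
F13 | step 8 | (3S)-3-hydroxy-7-methoxy-3-[2-methoxy-3-(3-methylbut-2-en-1-yl)-4-(prop-2-en-1-yloxy)phenyl]-5-(prop-2-en-1-yloxy)-2,3-dihydro-4H-chromen-4-one | COc1cc(OCC=C)c2c(c1)OC[C@@](O)(c1ccc(OCC=C)c(CC=C(C)C)c1OC)C2=O
F14 | step 6 | 2-[2-methoxy-3-(3-methylbut-2-en-1-yl)-4-{[2-(trimethylsilyl)ethoxy]methoxy}phenyl]-2-oxoethyl formate | O=COCC(=O)c1ccc(OCOCC[Si](C)(C)C)c(CC=C(C)C)c1OC
F15 | step 6 | 2-hydroxy-1-[2-methoxy-3-(3-methylbut-2-en-1-yl)-4-{[2-(trimethylsilyl)ethoxy]methoxy}phenyl]ethan-1-one | OCC(=O)c1ccc(OCOCC[Si](C)(C)C)c(CC=C(C)C)c1OC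
A1 | direct plan | diethyl 2-(methoxymethoxy)-2-[2-methoxy-4-(methoxymethoxy)-3-(3-methylbut-2-en-1-yl)phenyl]propanedioate | CCOC(=O)C(OCOC)(C(=O)OCC)c1ccc(OCOC)c(CC=C(C)C)c1OC
A2 | direct plan | (2S)-3-ethoxy-2-(methoxymethoxy)-2-[2-methoxy-4-(methoxymethoxy)-3-(3-methylbut-2-en-1-yl)phenyl]-3-oxopropanoic acid | OC(=O)[C@@](OCOC)(c1ccc(OCOC)c(CC=C(C)C)c1OC)C(=O)OCC
A3 | direct plan | ethyl (2S)-3-hydroxy-2-(methoxymethoxy)-2-[2-methoxy-4-(methoxymethoxy)-3-(3-methylbut-2-en-1-yl)phenyl]propanoate | OC[C@@](OCOC)(c1ccc(OCOC)c(CC=C(C)C)c1OC)C(=O)OCC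
A4 | direct plan | 5-methoxy-3-(methoxymethoxy)-2-(trimethylsilyl)phenyl trifluoromethanesulfonate | COc1cc(OCOC)c([Si](C)(C)C)c(OS(=O)(=O)C(F)(F)F)c1
A5 | direct plan | (3S)-7-methoxy-3,5-bis(methoxymethoxy)-3-[2-methoxy-4-(methoxymethoxy)-3-(3-methylbut-2-en-1-yl)phenyl]-2,3-dihydro-4H-chromen-4-one | COc1cc(OCOC)c2c(c1)OC[C@@](OCOC)(c1ccc(OCOC)c(CC=C(C)C)c1OC)C2=O
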